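The tetramer is assembled from two dimers joined last at C4(unit 2)–C8(unit 3). The strategy rests on building ring C of unit 3 around its C3–C4 bond: oxygen-bearing C3 sits next to a doubly benzylic C4 that already carries C8 of ring A of unit 4, with O3 trans to that aryl. A single amine-catalysed enamine addition to an ortho-quinone methide forms C3–C4, sets both stereocentres and closes ring C as a lactol through O1–C2. The precursor is an ortho-hydroxybenzhydrol whose carbinol carbon links the phloroglucinol-derived ring A of unit 3 to C8 of perbenzylated epicatechin.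

Key step: step 8

Conventions and assumptions
- Units are numbered 1 (catechin) to 4 (terminal epicatechin), with flavan numbering inside each unit; α/β refer to the usual flavan drawing in which the C2 aryl is α.
- Assumption: the carbinol epimers of 10 and 11 and the anomers of 16 are carried as mixtures, because these centres are erased in steps 8 and 9; their SMILES leave the centre undefined.
- Assumption: the sense of induction of the (S) catalyst follows the usual shielding model for diarylprolinol silyl ether enamines.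
- Assumption: the C4 leaving-group centre of 26 to 29 is written β as expected; it is lost on ionisation.

Step 1
Reactants: 1 (−)-epicatechin
Product: 2 5,7,3',4'-tetra-O-benzylepicatechin
Conditions: BnBr (4.4 equiv), K2CO3, DMF, 0 °C to rt, argon
Reagents that add atoms: benzyl bromide, BrCc1ccccc1
Why: Williamson etherification in which carbonate deprotonates only the four phenols, so the C3 alcohol and both stereocentres should stay untouched.

Step 2
Reactants: 2 5,7,3',4'-tetra-O-benzylepicatechin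
Product: 3 8-bromo-5,7,3',4'-tetra-O-benzylepicatechin
Conditions: NBS (1.0 equiv), CH2Cl2, −78 °C to rt
Reagents that add atoms: N-bromosuccinimide, O=C1CCC(=O)N1Br
Why: Electrophilic aromatic bromination, which should occur at C8 because it is the most nucleophilic position of the 5,7-dialkoxy ring A.

Step 3
Reactants: 3 8-bromo-5,7,3',4'-tetra-O-benzylepicatechin
Product: 4 8-bromo-3,5,7,3',4'-penta-O-benzylepicatechin
Conditions: NaH, BnBr, DMF, 0 °C to rt
Reagents that add atoms: benzyl bromide, BrCc1ccccc1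
Why: Williamson etherification of the C3 alkoxide removes the only acidic proton before halogen–lithium exchange and installs a group that leaves in the final hydrogenolysis.

Step 4
Reactants: 5 3,5-bis(benzyloxy)phenol
Product: 7 4,6-bis(benzyloxy)-2-hydroxybenzaldehyde, via ortho-hydroxymethyl phenol 6 (not isolated)
Conditions: (CH2O)n, MgCl2, Et3N, MeCN, reflux; then aq. HCl
Reagents that add atoms: paraformaldehyde (formaldehyde), C=O
Why: Magnesium-mediated ortho-formylation (Casnati–Skattebøl) delivers formaldehyde from the magnesium phenoxide to the carbon next to the OH (both ortho sites are equivalent), and a second formaldehyde oxidises 6 to the aldehyde.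

Step 5
Reactants: 7 4,6-bis(benzyloxy)-2-hydroxybenzaldehyde
Product: 8 4,6-bis(benzyloxy)-2-(triisopropylsilyloxy)benzaldehyde
Conditions: TIPSOTf, 2,6-lutidine, CH2Cl2, 0 °C
Reagents that add atoms: triisopropylsilyl trifluoromethanesulfonate, CC(C)[Si](OS(=O)(=O)C(F)(F)F)(C(C)C)C(C)C
Why: O-silylation masks the acidic phenol for the organolithium step, and the bulky triisopropylsilyl group should resist oxygen-to-oxygen migration onto the alkoxide formed in step 6.

Step 6
Reactants: 4 8-bromo-3,5,7,3',4'-penta-O-benzylepicatechin; 8 4,6-bis(benzyloxy)-2-(triisopropylsilyloxy)benzaldehyde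
Product: 10 [4,6-bis(benzyloxy)-2-(triisopropylsilyloxy)phenyl](3,5,7,3',4'-penta-O-benzylepicatechin-8-yl)methanol, via 8-lithio-penta-O-benzylepicatechin 9 (not isolated)
Conditions: n-BuLi (1.05 equiv), THF, −78 °C; then 8 (1.3 equiv), −78 °C; AcOH quench at −78 °C
Reagents that add atoms: none
Why: Bromine–lithium exchange at C8 then 1,2-addition of the aryllithium to the aldehyde makes the C4(unit 3)–C8(unit 4) bond, and the new carbinol centre forms without control because it is erased in step 8.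

Step 7
Reactants: 10 [4,6-bis(benzyloxy)-2-(triisopropylsilyloxy)phenyl](3,5,7,3',4'-penta-O-benzylepicatechin-8-yl)methanol
Product: 11 [4,6-bis(benzyloxy)-2-hydroxyphenyl](3,5,7,3',4'-penta-O-benzylepicatechin-8-yl)methanol
Conditions: TBAF (1.1 equiv), AcOH (1.1 equiv), THF, 0 °C; used at once without chromatography
Reagents that add atoms: none
Why: Fluoride cleavage of the aryl silyl ether under acetate buffering should free the phenol without ionising the acid-labile benzhydrol.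

Step 8
Reactants: 11 [4,6-bis(benzyloxy)-2-hydroxyphenyl](3,5,7,3',4'-penta-O-benzylepicatechin-8-yl)methanol; 12 (tert-butyldimethylsilyloxy)acetaldehyde
Product: 16 5,7-bis(benzyloxy)-3α-(tert-butyldimethylsilyloxy)-4β-(3,5,7,3',4'-penta-O-benzylepicatechin-8-yl)chroman-2-ol (unit 3 lactol), via ortho-quinone methide 13 (not isolated), via catalyst enamine 14 (not isolated), via hydroxy aldehyde 15 (not isolated)
Conditions: (S)-2-[diphenyl(trimethylsilyloxy)methyl]pyrrolidine (20 mol%), PhCO2H (20 mol%), 12 (3 equiv), CH2Cl2, 0 °C to rt; 11 added slowly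
Reagents that add atoms: none
Why: Benzoic acid helps 11 lose water to the ortho-quinone methide 13, which only ring A of unit 3 can form because it carries the sole free phenol, while the catalyst condenses with 12 to the E-enamine 14; the enamine carbon attacks the methide carbon (C3–C4), the iminium is hydrolysed to hydroxy aldehyde 15, and the phenol adds to the aldehyde to give 16. The closest known reaction type is the amine-catalysed formal [4+2] (Michael addition then hemiacetalisation) of aldehydes with ortho-quinone methides generated in situ, which gives 3,4-trans-chroman-2-ols. Ring C closes by reversible 6-exo-trig attack of the phenol oxygen on the aldehyde carbon (O1–C2). C3 is set by the catalyst, whose diphenyl(silyloxy)methyl group blocks one face of the anti E-enamine so that the electrophile is taken up on the other face (O3 α, 3R), and C4 is set relative to C3 by the synclinal open transition state between the E-enamine and the E-methide that keeps the C4 aryl away from the pyrrolidine (4β, trans to O3); the anomeric C2 is not controlled and does not matter. The step needs C-alkylation of the enamine to outrun attack of a second phenol on the methide, which slow addition of 11 to excess 12 and the much higher nucleophilicity of the enamine should secure, and it needs an unambiguous union with unit 4, which the C4–C8 bond already present in 11 guarantees.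

Step 9
Reactants: 16 unit 3 lactol; 17 4-bromo-1,2-bis(benzyloxy)benzene
Product: 20 (1,2-anti)-1-[3,4-bis(benzyloxy)phenyl]-3-[4,6-bis(benzyloxy)-2-hydroxyphenyl]-2-(tert-butyldimethylsilyloxy)-3-(3,5,7,3',4'-penta-O-benzylepicatechin-8-yl)propan-1-ol, via 3,4-bis(benzyloxy)phenyllithium 18 (not isolated), via aryltitanium triisopropoxide 19 (not isolated)
Conditions: 17, n-BuLi, THF, −78 °C; ClTi(OiPr)3, −78 to −40 °C; then 16, −40 to 0 °C (4 equiv of 19); aq. NH4Cl
Reagents that add atoms: none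
Why: Transmetalation gives a non-chelating aryltitanium that adds to the aldehyde of the ring-opened lactol (15) under polar Felkin–Anh control, so the new C2 carbinol should form anti to the bulky C3 silyloxy group.

Step 10
Reactants: 20 (1,2-anti) carbinol
Product: 21 3-O-(tert-butyldimethylsilyl)-5,7,3',4'-tetra-O-benzylepicatechin-(4β→8)-3,5,7,3',4'-penta-O-benzylepicatechin
Conditions: PPh3, DIAD, THF, 0 °C to rt
Reagents that add atoms: none
Why: Intramolecular Mitsunobu etherification in which the phenol, the only acidic OH, displaces the activated benzylic oxygen by 6-exo-tet SN2 closure with inversion at C2, turning the 2,3-anti carbinol into the 2,3-cis (2R) flavan.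

Step 11
Reactants: 21 silylated units 3–4 dimer
Product: 22 5,7,3',4'-tetra-O-benzylepicatechin-(4β→8)-3,5,7,3',4'-penta-O-benzylepicatechin
Conditions: HF·pyridine, pyridine, THF, 0 °C to rt
Reagents that add atoms: none
Why: Fluoride-mediated desilylation of the secondary silyl ether under buffered conditions should leave the benzyl ethers and the interflavan bond intact.

Step 12
Reactants: 23 (+)-catechin
Product: 24 5,7,3',4'-tetra-O-benzylcatechin
Conditions: BnBr (4.4 equiv), K2CO3, DMF, 0 °C to rt, argon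
Reagents that add atoms: benzyl bromide, BrCc1ccccc1
Why: Williamson etherification of the four phenols only, as in step 1.

Step 13
Reactants: 24 5,7,3',4'-tetra-O-benzylcatechin
Product: 25 8-bromo-5,7,3',4'-tetra-O-benzylcatechin
Conditions: NBS (1.0 equiv), CH2Cl2, −78 °C to rt
Reagents that add atoms: N-bromosuccinimide, O=C1CCC(=O)N1Br
Why: Electrophilic aromatic bromination at C8 caps the most nucleophilic site of unit 1, so that the later C4 cation cannot condense with its own kind there.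

Step 14
Reactants: 25 8-bromo-5,7,3',4'-tetra-O-benzylcatechin
Product: 26 8-bromo-4β-(2-ethoxyethoxy)-5,7,3',4'-tetra-O-benzylcatechin
Conditions: DDQ (2 equiv), 2-ethoxyethanol, CH2Cl2, rt
Reagents that add atoms: 2-ethoxyethanol, CCOCCO
Why: DDQ benzylic oxidation abstracts hydride from C4 to a cation stabilised by O1 and the 5,7-oxygens, which the alcohol traps (expected mainly on the β face).

Step 15
Reactants: 26 8-bromo-4β-(2-ethoxyethoxy)-5,7,3',4'-tetra-O-benzylcatechin
Product: 27 3-O-acetyl-8-bromo-4β-(2-ethoxyethoxy)-5,7,3',4'-tetra-O-benzylcatechin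
Conditions: Ac2O, pyridine, DMAP (cat.), CH2Cl2, rt
Reagents that add atoms: acetic anhydride, CC(=O)OC(C)=O
Why: DMAP-catalysed acylation of the C3 alcohol installs the neighbouring group that steers the interflavan bond of step 18.

Step 16
Reactants: 3 8-bromo-5,7,3',4'-tetra-O-benzylepicatechin
Product: 28 8-bromo-4β-(2-ethoxyethoxy)-5,7,3',4'-tetra-O-benzylepicatechin
Conditions: DDQ (2 equiv), 2-ethoxyethanol, CH2Cl2, rt
Reagents that add atoms: 2-ethoxyethanol, CCOCCO
Why: DDQ benzylic oxidation at C4 as in step 14, with the alcohol entering trans to O3 and to the C2 aryl (β).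

Step 17
Reactants: 28 8-bromo-4β-(2-ethoxyethoxy)-5,7,3',4'-tetra-O-benzylepicatechin
Product: 29 8-bromo-4β-(2,6-dimethylphenylthio)-5,7,3',4'-tetra-O-benzylepicatechin
Conditions: 2,6-Me2C6H3SH (2 equiv), BF3·OEt2 (cat.), CH2Cl2, −78 to −30 °C
Reagents that add atoms: 2,6-dimethylbenzenethiol, Cc1cccc(C)c1S
Why: Lewis acid-mediated SN1 exchange at C4 in which the thiol attacks the cation on the β face trans to O3, giving a hindered thioether that hard Lewis acids leave alone and silver can later ionise.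

Step 18
Reactants: 27 3-O-acetyl-8-bromo-4β-(2-ethoxyethoxy)-5,7,3',4'-tetra-O-benzylcatechin; 29 8-bromo-4β-(2,6-dimethylphenylthio)-5,7,3',4'-tetra-O-benzylepicatechin
Product: 30 [3-O-acetyl-8-bromo-5,7,3',4'-tetra-O-benzylcatechin]-(4α→6)-[8-bromo-4β-(2,6-dimethylphenylthio)-5,7,3',4'-tetra-O-benzylepicatechin]
Conditions: BF3·OEt2 (0.5 equiv), CH2Cl2, −78 to −20 °C; 29 (3 equiv), 27 added slowly
Reagents that add atoms: none
Why: Friedel–Crafts alkylation by the flavan-4-yl cation of 27, in which the 3-acetoxy group bridges the β face so that C6 of 29, its only free ring A position, attacks from the α face (4α, 3,4-trans) while the thioether stays intact.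

Step 19
Reactants: 30 units 1–2 thioether dimer; 22 units 3–4 dimer
Product: 31 protected tetramer (3-O-acetyl on unit 1 and 8-bromo on units 1 and 2 and 17 benzyl ethers)
Conditions: AgBF4 (2 equiv), 2,6-di-tert-butyl-4-methylpyridine (2 equiv), THF, −20 to 0 °C, dark; 22 (1.5 equiv)
Reagents that add atoms: none
Why: Silver-promoted ionisation of the C4–S bond gives the unit 2 C4 cation, which the most nucleophilic arene position of 22, C8 of unit 3, should attack from the β face trans to O3 and to the C2 aryl (4β) in a Friedel–Crafts interflavan coupling.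

Step 20
Reactants: 31 protected tetramer
Product: 32 deacetylated tetramer
Conditions: NaOMe (cat.), MeOH/THF, rt
Reagents that add atoms: none
Why: Zemplén transesterification removes the single acetate before any base-sensitive free phenol is exposed.

Step 21
Reactants: 32 deacetylated tetramer
Product: 33 CNP0228086.1
Conditions: H2 (1 atm), Pd(OH)2/C, Et3N (2.5 equiv), THF/MeOH/H2O, rt
Reagents that add atoms: none
Why: Catalytic hydrogenolysis cleaves the 17 benzyl ethers and both aryl C–Br bonds while Et3N traps HBr, and no stereocentre is touched.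

Compound list
1 | (−)-epicatechin | Oc1cc(O)c2c(c1)O[C@H](c1ccc(O)c(O)c1)[C@H](O)C2 | starting material
2 | 5,7,3',4'-tetra-O-benzylepicatechin | c1c(OCc9ccccc9)cc(OCc9ccccc9)c2c1O[C@H](c8ccc(OCc9ccccc9)c(OCc9ccccc9)c8)[C@H](O)C2 | intermediate
3 | 8-bromo-5,7,3',4'-tetra-O-benzylepicatechin | Brc1c(OCc9ccccc9)cc(OCc9ccccc9)c2c1O[C@H](c8ccc(OCc9ccccc9)c(OCc9ccccc9)c8)[C@H](O)C2 | intermediate
4 | 8-bromo-3,5,7,3',4'-penta-O-benzylepicatechin | Brc1c(OCc9ccccc9)cc(OCc9ccccc9)c2c1O[C@H](c8ccc(OCc9ccccc9)c(OCc9ccccc9)c8)[C@H](OCc9ccccc9)C2 | intermediate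
5 | 3,5-bis(benzyloxy)phenol | Oc1cc(OCc2ccccc2)cc(OCc2ccccc2)c1 | starting material
6 | 3,5-bis(benzyloxy)-2-(hydroxymethyl)phenol (magnesium salt in the flask) | OCc1c(O)cc(OCc2ccccc2)cc1OCc1ccccc1 | intermediate
7 | 4,6-bis(benzyloxy)-2-hydroxybenzaldehyde | O=Cc1c(O)cc(OCc2ccccc2)cc1OCc1ccccc1 | intermediate
8 | 4,6-bis(benzyloxy)-2-(triisopropylsilyloxy)benzaldehyde | O=Cc1c(O[Si](C(C)C)(C(C)C)C(C)C)cc(OCc2ccccc2)cc1OCc1ccccc1 | intermediate
9 | 8-lithio-3,5,7,3',4'-penta-O-benzylepicatechin | [Li]c1c(OCc9ccccc9)cc(OCc9ccccc9)c2c1O[C@H](c8ccc(OCc9ccccc9)c(OCc9ccccc9)c8)[C@H](OCc9ccccc9)C2 | intermediate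
10 | [4,6-bis(benzyloxy)-2-(triisopropylsilyloxy)phenyl](3,5,7,3',4'-penta-O-benzylepicatechin-8-yl)methanol (both carbinol epimers) | CC(C)[Si](C(C)C)(C(C)C)Oc1cc(OCc9ccccc9)cc(OCc9ccccc9)c1C(O)c1c(OCc9ccccc9)cc(OCc9ccccc9)c2c1O[C@H](c8ccc(OCc9ccccc9)c(OCc9ccccc9)c8)[C@H](OCc9ccccc9)C2 | intermediate
11 | [4,6-bis(benzyloxy)-2-hydroxyphenyl](3,5,7,3',4'-penta-O-benzylepicatechin-8-yl)methanol (both carbinol epimers; precursor of the key step) | Oc1cc(OCc9ccccc9)cc(OCc9ccccc9)c1C(O)c1c(OCc9ccccc9)cc(OCc9ccccc9)c2c1O[C@H](c8ccc(OCc9ccccc9)c(OCc9ccccc9)c8)[C@H](OCc9ccccc9)C2 | intermediate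
12 | (tert-butyldimethylsilyloxy)acetaldehyde | CC(C)(C)[Si](C)(C)OCC=O | starting material
13 | ortho-quinone methide of 11 (E; methide carbon is C4 of unit 3 and carries C8 of unit 4) | O=C1C=C(OCc9ccccc9)C=C(OCc9ccccc9)/C1=C\c1c(OCc9ccccc9)cc(OCc9ccccc9)c2c1O[C@H](c8ccc(OCc9ccccc9)c(OCc9ccccc9)c8)[C@H](OCc9ccccc9)C2 | intermediate
14 | E-enamine of 12 with (S)-2-[diphenyl(trimethylsilyloxy)methyl]pyrrolidine | CC(C)(C)[Si](C)(C)O/C=C/N1CCC[C@H]1C(c2ccccc2)(c2ccccc2)O[Si](C)(C)C | intermediate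
15 | (2R)-3-[4,6-bis(benzyloxy)-2-hydroxyphenyl]-2-(tert-butyldimethylsilyloxy)-3-(3,5,7,3',4'-penta-O-benzylepicatechin-8-yl)propanal (open form of 16) | O=C[C@H](O[Si](C)(C)C(C)(C)C)[C@H](c1c(O)cc(OCc9ccccc9)cc1OCc9ccccc9)c1c(OCc9ccccc9)cc(OCc9ccccc9)c2c1O[C@H](c8ccc(OCc9ccccc9)c(OCc9ccccc9)c8)[C@H](OCc9ccccc9)C2 | intermediate
16 | 5,7-bis(benzyloxy)-3α-(tert-butyldimethylsilyloxy)-4β-(3,5,7,3',4'-penta-O-benzylepicatechin-8-yl)chroman-2-ol (unit 3 lactol; both anomers; 3,4-trans) | c1c(OCc9ccccc9)cc(OCc9ccccc9)c3c1OC(O)[C@H](O[Si](C)(C)C(C)(C)C)[C@H]3c1c(OCc9ccccc9)cc(OCc9ccccc9)c2c1O[C@H](c8ccc(OCc9ccccc9)c(OCc9ccccc9)c8)[C@H](OCc9ccccc9)C2 | intermediate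
17 | 4-bromo-1,2-bis(benzyloxy)benzene | Brc1ccc(OCc2ccccc2)c(OCc2ccccc2)c1 | starting material
18 | 3,4-bis(benzyloxy)phenyllithium | [Li]c1ccc(OCc2ccccc2)c(OCc2ccccc2)c1 | intermediate
19 | [3,4-bis(benzyloxy)phenyl]Ti(OiPr)3 | CC(C)O[Ti](OC(C)C)(OC(C)C)c1ccc(OCc2ccccc2)c(OCc2ccccc2)c1 | intermediate
20 | (1,2-anti)-1-[3,4-bis(benzyloxy)phenyl]-3-[4,6-bis(benzyloxy)-2-hydroxyphenyl]-2-(tert-butyldimethylsilyloxy)-3-(3,5,7,3',4'-penta-O-benzylepicatechin-8-yl)propan-1-ol | O[C@@H](c8ccc(OCc9ccccc9)c(OCc9ccccc9)c8)[C@H](O[Si](C)(C)C(C)(C)C)[C@H](c1c(O)cc(OCc9ccccc9)cc1OCc9ccccc9)c1c(OCc9ccccc9)cc(OCc9ccccc9)c2c1O[C@H](c8ccc(OCc9ccccc9)c(OCc9ccccc9)c8)[C@H](OCc9ccccc9)C2 | intermediate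
21 | 3-O-(tert-butyldimethylsilyl)-5,7,3',4'-tetra-O-benzylepicatechin-(4β→8)-3,5,7,3',4'-penta-O-benzylepicatechin | c1c(OCc9ccccc9)cc(OCc9ccccc9)c3c1O[C@H](c8ccc(OCc9ccccc9)c(OCc9ccccc9)c8)[C@H](O[Si](C)(C)C(C)(C)C)[C@H]3c1c(OCc9ccccc9)cc(OCc9ccccc9)c2c1O[C@H](c8ccc(OCc9ccccc9)c(OCc9ccccc9)c8)[C@H](OCc9ccccc9)C2 | intermediate
22 | 5,7,3',4'-tetra-O-benzylepicatechin-(4β→8)-3,5,7,3',4'-penta-O-benzylepicatechin (free 3-OH on unit 3) | c1c(OCc9ccccc9)cc(OCc9ccccc9)c3c1O[C@H](c8ccc(OCc9ccccc9)c(OCc9ccccc9)c8)[C@H](O)[C@H]3c1c(OCc9ccccc9)cc(OCc9ccccc9)c2c1O[C@H](c8ccc(OCc9ccccc9)c(OCc9ccccc9)c8)[C@H](OCc9ccccc9)C2 | intermediate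
23 | (+)-catechin | Oc1cc(O)c2c(c1)O[C@H](c1ccc(O)c(O)c1)[C@@H](O)C2 | starting material
24 | 5,7,3',4'-tetra-O-benzylcatechin | c1c(OCc9ccccc9)cc(OCc9ccccc9)c2c1O[C@H](c8ccc(OCc9ccccc9)c(OCc9ccccc9)c8)[C@@H](O)C2 | intermediate
25 | 8-bromo-5,7,3',4'-tetra-O-benzylcatechin | Brc1c(OCc9ccccc9)cc(OCc9ccccc9)c2c1O[C@H](c8ccc(OCc9ccccc9)c(OCc9ccccc9)c8)[C@@H](O)C2 | intermediate
26 | 8-bromo-4β-(2-ethoxyethoxy)-5,7,3',4'-tetra-O-benzylcatechin | Brc1c(OCc9ccccc9)cc(OCc9ccccc9)c2c1O[C@H](c8ccc(OCc9ccccc9)c(OCc9ccccc9)c8)[C@@H](O)[C@H]2OCCOCC | intermediate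
27 | 3-O-acetyl-8-bromo-4β-(2-ethoxyethoxy)-5,7,3',4'-tetra-O-benzylcatechin | Brc1c(OCc9ccccc9)cc(OCc9ccccc9)c2c1O[C@H](c8ccc(OCc9ccccc9)c(OCc9ccccc9)c8)[C@@H](OC(C)=O)[C@H]2OCCOCC | intermediate
28 | 8-bromo-4β-(2-ethoxyethoxy)-5,7,3',4'-tetra-O-benzylepicatechin | Brc1c(OCc9ccccc9)cc(OCc9ccccc9)c2c1O[C@H](c8ccc(OCc9ccccc9)c(OCc9ccccc9)c8)[C@H](O)[C@H]2OCCOCC | intermediate
29 | 8-bromo-4β-(2,6-dimethylphenylthio)-5,7,3',4'-tetra-O-benzylepicatechin | Brc1c(OCc9ccccc9)cc(OCc9ccccc9)c2c1O[C@H](c8ccc(OCc9ccccc9)c(OCc9ccccc9)c8)[C@H](O)[C@H]2Sc1c(C)cccc1C | intermediate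
30 | [3-O-acetyl-8-bromo-5,7,3',4'-tetra-O-benzylcatechin]-(4α→6)-[8-bromo-4β-(2,6-dimethylphenylthio)-5,7,3',4'-tetra-O-benzylepicatechin] | Brc1c(OCc9ccccc9)cc(OCc9ccccc9)c2c1O[C@H](c8ccc(OCc9ccccc9)c(OCc9ccccc9)c8)[C@@H](OC(C)=O)[C@@H]2c1c(OCc9ccccc9)c(Br)c2c(c1OCc9ccccc9)[C@H](Sc1c(C)cccc1C)[C@@H](O)[C@@H](c8ccc(OCc9ccccc9)c(OCc9ccccc9)c8)O2 | intermediate
31 | protected tetramer: unit 1 3-O-acetyl-8-bromo-tetra-O-benzyl, unit 2 8-bromo-tetra-O-benzyl, unit 3 tetra-O-benzyl, unit 4 penta-O-benzyl | Brc1c(OCc9ccccc9)cc(OCc9ccccc9)c2c1O[C@H](c8ccc(OCc9ccccc9)c(OCc9ccccc9)c8)[C@@H](OC(C)=O)[C@@H]2c1c(OCc9ccccc9)c(Br)c2c(c1OCc9ccccc9)[C@H](c1c(OCc9ccccc9)cc(OCc9ccccc9)c3c1O[C@H](c8ccc(OCc9ccccc9)c(OCc9ccccc9)c8)[C@H](O)[C@H]3c1c(OCc9ccccc9)cc(OCc9ccccc9)c3c1O[C@H](c8ccc(OCc9ccccc9)c(OCc9ccccc9)c8)[C@H](OCc9ccccc9)C3)[C@@H](O)[C@@H](c8ccc(OCc9ccccc9)c(OCc9ccccc9)c8)O2 | intermediate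
32 | deacetylated tetramer (as 31 with free 3-OH on unit 1) | Brc1c(OCc9ccccc9)cc(OCc9ccccc9)c2c1O[C@H](c8ccc(OCc9ccccc9)c(OCc9ccccc9)c8)[C@@H](O)[C@@H]2c1c(OCc9ccccc9)c(Br)c2c(c1OCc9ccccc9)[C@H](c1c(OCc9ccccc9)cc(OCc9ccccc9)c3c1O[C@H](c8ccc(OCc9ccccc9)c(OCc9ccccc9)c8)[C@H](O)[C@H]3c1c(OCc9ccccc9)cc(OCc9ccccc9)c3c1O[C@H](c8ccc(OCc9ccccc9)c(OCc9ccccc9)c8)[C@H](OCc9ccccc9)C3)[C@@H](O)[C@@H](c8ccc(OCc9ccccc9)c(OCc9ccccc9)c8)O2 | intermediate
33 | CNP0228086.1 | Oc1cc(O)c2c(c1)O[C@H](c1ccc(O)c(O)c1)[C@@H](O)[C@@H]2c1c(O)cc2c(c1O)[C@H](c1c(O)cc(O)c3c1O[C@H](c1ccc(O)c(O)c1)[C@H](O)[C@H]3c1c(O)cc(O)c3c1O[C@H](c1ccc(O)c(O)c1)[C@H](O)C3)[C@@H](O)[C@@H](c1ccc(O)c(O)c1)O2 | target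

Total step count: 21
Longest linear sequence: 12 steps (steps 1, 2, 3, 6, 7, 8, 9, 10, 11, 19, 20, 21)

Steps most likely to fail

1. Step 8. The quinone methide carries two benzyloxy donors and a trioxygenated aryl group, so enamine addition may be slow and attack by the free phloroglucinol-type ring of a second molecule may compete. The C5 benzyloxy group may erode the E geometry of the methide and with it the 3,4-trans selectivity, and the stereocentres of unit 4 may oppose the catalyst. The fallback gives up the annulation and makes the units 3–4 dimer by flavan-4-yl cation chemistry. It sets out from 2: oxidation with DDQ and 2-ethoxyethanol in CH2Cl2 gives 4β-(2-ethoxyethoxy)-5,7,3',4'-tetra-O-benzylepicatechin F1, and a second portion of 2 is benzylated at O3 (NaH, BnBr, DMF) to 3,5,7,3',4'-penta-O-benzylepicatechin F2. TMSOTf (cat.) in CH2Cl2 at −78 °C with excess F2 should join C4 of F1 to C8 of F2 on the β face, trans to O3 and to the C2 aryl. The fallback comes back to the route at 22.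

2. Step 9. The lactol may open incompletely, or the aryl group may be delivered through a titanium phenoxide or a chelate instead of the Felkin–Anh mode, giving poor facial selectivity at C2 that step 10 would carry into the ring.

3. Step 18. Attack at the hindered, bromine-deactivated C6 of 29 may be slow, so that the cation of 27 is consumed by oligomerisation through its own C6 or the thio group migrates between units. The fallback activates unit 2 late and sets out from 27 and 3. BF3·OEt2 or TMSOTf (cat.) in CH2Cl2 at −78 to −20 °C with excess 3 gives [3-O-acetyl-8-bromo-5,7,3',4'-tetra-O-benzylcatechin]-(4α→6)-[8-bromo-5,7,3',4'-tetra-O-benzylepicatechin] F3. DDQ with 2-ethoxyethanol then oxidises the only remaining ring CH2, C4 of unit 2, to the 4β-(2-ethoxyethoxy) dimer F4. TMSOTf (cat.) at −78 °C couples F4 with 22 at C8 of unit 3. The fallback comes back at 31.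

Further compounds
F1 | step 8 | 4β-(2-ethoxyethoxy)-5,7,3',4'-tetra-O-benzylepicatechin | c1c(OCc9ccccc9)cc(OCc9ccccc9)c2c1O[C@H](c8ccc(OCc9ccccc9)c(OCc9ccccc9)c8)[C@H](O)[C@H]2OCCOCC
F2 | step 8 | 3,5,7,3',4'-penta-O-benzylepicatechin | c1c(OCc9ccccc9)cc(OCc9ccccc9)c2c1O[C@H](c8ccc(OCc9ccccc9)c(OCc9ccccc9)c8)[C@H](OCc9ccccc9)C2
F3 | step 18 | [3-O-acetyl-8-bromo-5,7,3',4'-tetra-O-benzylcatechin]-(4α→6)-[8-bromo-5,7,3',4'-tetra-O-benzylepicatechin] | Brc1c(OCc9ccccc9)cc(OCc9ccccc9)c2c1O[C@H](c8ccc(OCc9ccccc9)c(OCc9ccccc9)c8)[C@@H](OC(C)=O)[C@@H]2c1c(OCc9ccccc9)c(Br)c2c(c1OCc9ccccc9)C[C@@H](O)[C@@H](c8ccc(OCc9ccccc9)c(OCc9ccccc9)c8)O2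
F4 | step 18 | [3-O-acetyl-8-bromo-5,7,3',4'-tetra-O-benzylcatechin]-(4α→6)-[8-bromo-4β-(2-ethoxyethoxy)-5,7,3',4'-tetra-O-benzylepicatechin] | Brc1c(OCc9ccccc9)cc(OCc9ccccc9)c2c1O[C@H](c8ccc(OCc9ccccc9)c(OCc9ccccc9)c8)[C@@H](OC(C)=O)[C@@H]2c1c(OCc9ccccc9)c(Br)c2c(c1OCc9ccccc9)[C@H](OCCOCC)[C@@H](O)[C@@H](c8ccc(OCc9ccccc9)c(OCc9ccccc9)c8)O2
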